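The constants used here were chosen freely, and the outcome is calculated.

I could not have the whole charge of reagent at work in the reaction phase, for the two phases share it.

    reagent in the reaction phase ⇌ reagent in the second phase, rate k1*([reagent in the reaction phase] - [reagent in the second phase]/K1) per volume of the first phase (K1 = 0.52, k1 = 0.15 min⁻¹)
    starting material + reagent in the reaction phase → target (k2 = 0.021 M⁻¹ min⁻¹)
    target → over-reaction product (k3 = 0.088 min⁻¹)
    starting material + protic impurity → quenched substrate (k4 = 0.045 M⁻¹ min⁻¹)

starting material 2.0 M; reagent in the second phase 0.950 equiv; protic impurity 0.400 M; time 25 min; volume of the second phase over the first 2.0

- in the second phase: reagent in the second phase; everything else is in the first
- charges count per volume of the first phase; a concentration in a rate is the amount of a species over the volume of its own phase; every rate counts per litre of the first phase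
- run time (flask): 25 min

- midnight: doubling the amount of reagent in the second phase, all else as stated
- noon: doubling the transfer coefficient of step 1, all else as stated

1. amount of target at 25 min, in percent of the starting material charged
2. the change that raises the amount of target at 25 min, in percent of the starting material charged most ("none" if none brings more than 2 percentage points) (midnight / noon / none)
3. amount of target at 25 min, in percent of the starting material charged, after noon

**Free reagent.** The transfer relaxes in 3.40 min, which is shorter than the run of 25 min, so I took it as settled. The reaction phase then keeps a share 0.490 of the reagent, one over one plus the partition ratio times the volume ratio. With none of it consumed yet, that gave c(reagent in the reaction phase) = 0.931 M, and I carried this as the free reagent.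

**Turned round.** I looked for the condition under which target is not held down by its own loss: starting material turning into target faster than target turns into over-reaction product. I named the balance ratio: the pseudo-first-order constant of making, free reagent times the constant of step two, over the constant of the loss of target, 0.222. That condition asks the ratio to pass one, and with the free reagent of this flask it stood below one. So I expected c(target) near the ratio times c(starting material).

**My estimate.** The protic impurity could take at most 20.0% of the starting material; I took that whole share off at once and let the rest decay to target at the free reagent, which left 49.1% as my rough figure. That gave an estimate of 10.9% of target. Midnight takes the ratio to 0.444, noon does not enter it, so I chose midnight.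

**The forecast.** It gave 9.8%, midnight and 10.2% after noon, saying of the transfer “doubling it adds little”. My figure stood above its figure.

**The simulation.** The flask gave 9.88% and 10.1% after noon. Midnight gained 6.5 percentage points and noon 0.17 points, so the best change was midnight.

**Balance read.** At 25.0 min in the flask, the half-life of target by over-reaction was 7.9 min against 51 min for starting material going to target, a balance ratio of 0.156; on 58.3% of starting material that gives 9.09%, and target was made at 0.918 of the rate of its loss. In the neighbouring flask charged at 0.50 M of starting material, equivalents held, the ratio scales to 0.0556, which on its 63.4% of starting material gives 3.53%, and that flask held 3.17% of target.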